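A direct plan would build the unprenylated flavone first: the dibrominated aroylacetate A1 would be fused in a melt with the parent triphenol of ring A to give the dibromoflavone A2. The three phenols would be capped, C8 would be iodinated to give the 8-iodide A3, and all three prenyl groups would then be attached at once by Stille coupling before the acetals were cleaved.
Its weakest steps would be:
- the solvent-free pyrone fusion at about 240 °C, which would need excess ketoester and would leave a phenolic melt that is hard to purify;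
- the iodination of the assembled core, where C8 would have to win over C6 and C3 on substrate bias alone;
- the threefold prenyl transfer from tin on the most advanced material, where each of three sites (two of them flanking one hindered ether) would have to couple at the linear end of the allyl group.
Half of the carbon skeleton would arrive only in the step before the last, after two steps that add no carbon.

**Plan of the new route**
The retrosynthesis cuts ring C at O1–C8a and C4–C4a in one operation (and then O1–C2): an aryne of ring A inserts into the carboxyl C–O bond of the arylpropiolic acid of ring B.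
This is possible because O1 and C4 sit on neighbouring carbons (C8a, C4a) of ring A. The oxygen on C5, directly beside C4a, polarises the C4a≡C8a triple bond, so the carboxylate oxygen adds at C8a (next to the C8 prenyl group) and the acyl carbon ends on C4a.
Ring A and ring B are each finished first, with their prenyl groups, from a simple phenol; ring C forms last.
On ring A the third oxygen of the triphenol steers bromine and the prenyl group to its two ortho carbons and then leaves as triflate, so the C8/C6 question is settled on a small phenol. No melt condensation, no halogenation of the core and no prenyl cross-coupling occur.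

Key step: step 8

Step 1
Reactants: 1 benzene-1,3,5-triol (phloroglucinol); 2 chloromethyl ethyl ether
Product: 4 3,5-bis(ethoxymethoxy)phenol, via 5-(ethoxymethoxy)benzene-1,3-diol 3 (not isolated)
Conditions: 2 (2.0 equiv), K2CO3 (2.2 equiv), acetone, 0 °C to rt; chromatography
Reagents that add atoms: none
Why: Williamson-type O-alkylation with a chloromethyl ether, in which two equivalents should give the bis-ether as the main statistical product beside separable mono- and tris-ethers, and the threefold symmetry of 1 allows only one bis-ether (no stereocentre).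

Step 2
Reactants: 4 3,5-bis(ethoxymethoxy)phenol
Product: 5 2-bromo-3,5-bis(ethoxymethoxy)phenol
Conditions: NBS (1.0 equiv), CH2Cl2, −78 °C to −40 °C, dark
Reagents that add atoms: N-bromosuccinimide (NBS), O=C1CCC(=O)N1Br
Why: Electrophilic aromatic bromination ortho to the free hydroxyl group, where the carbon between OH and one acetal oxygen should be attacked at low temperature in preference to the more crowded carbon between the two acetals (as with other 3,5-dialkoxyphenols), the two ortho carbons being equivalent.

Step 3
Reactants: 5 2-bromo-3,5-bis(ethoxymethoxy)phenol; 6 1-bromo-3-methylbut-2-ene (prenyl bromide)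
Product: 7 2-bromo-3,5-bis(ethoxymethoxy)-6-(3-methylbut-2-en-1-yl)phenol
Conditions: NaH (1.1 equiv), toluene, 0 °C; 6 (1.1 equiv), rt, 16 h; NH4Cl (aq)
Reagents that add atoms: none
Why: Ortho C-alkylation of a sodium phenoxide in a non-polar solvent, where the tight ion pair delivers the allylic bromide by SN2 to the ring carbon beside the oxygen; only one such carbon is free, so the prenyl group lands on the future C8.

Step 4
Reactants: 7 2-bromo-3,5-bis(ethoxymethoxy)-6-(3-methylbut-2-en-1-yl)phenol
Product: 10 3,5-bis(ethoxymethoxy)-2-(3-methylbut-2-en-1-yl)-6-(trimethylsilyl)phenyl trifluoromethanesulfonate, via aryl trimethylsilyl ether 8 (not isolated), via lithium 2-silylphenolate 9 (not isolated)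
Conditions: HMDS (1.5 equiv), THF, 65 °C, then evaporation; n-BuLi (1.1 equiv), THF, −100 °C to −80 °C; Tf2O (1.2 equiv), −100 °C to −78 °C; NaHCO3 (aq)
Reagents that add atoms: hexamethyldisilazane (HMDS), C[Si](C)(C)N[Si](C)(C)C; trifluoromethanesulfonic anhydride (Tf2O), O=S(=O)(OS(=O)(=O)C(F)(F)F)C(F)(F)F
Why: O-silylation, bromine–lithium exchange and anionic 1,3 shift of silicon from oxygen to carbon (retro-Brook rearrangement) put the silyl group on the former bromine carbon, and the lithium phenolate is trapped as the triflate, the standard entry to ortho-silylaryl triflates, which the prenyl group and the acetals should tolerate at these temperatures.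

Step 5
Reactants: 11 4-iodophenol; 6 1-bromo-3-methylbut-2-ene (prenyl bromide)
Product: 13 4-iodo-2,6-bis(3-methylbut-2-en-1-yl)phenol, via 4-iodo-2-(3-methylbut-2-en-1-yl)phenol 12 (not isolated)
Conditions: NaH (2.2 equiv), toluene, 0 °C; 6 (2.2 equiv), rt, 24 h; NH4Cl (aq)
Reagents that add atoms: none
Why: Twofold ortho C-prenylation of sodium 4-iodophenoxide in toluene, a reaction type established for para-halophenols, which fills both carbons beside the oxygen because the para carbon is blocked by iodine.

Step 6
Reactants: 13 4-iodo-2,6-bis(3-methylbut-2-en-1-yl)phenol; 2 chloromethyl ethyl ether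
Product: 14 2-(ethoxymethoxy)-5-iodo-1,3-bis(3-methylbut-2-en-1-yl)benzene
Conditions: NaH (1.3 equiv), 2 (1.3 equiv), DMF, 0 °C to rt
Reagents that add atoms: none
Why: Williamson-type O-alkylation of the hindered phenoxide with a small, reactive chloromethyl ether; the acetal keeps this phenol from adding to the aryne in step 8.

Step 7
Reactants: 14 2-(ethoxymethoxy)-5-iodo-1,3-bis(3-methylbut-2-en-1-yl)benzene; 15 prop-2-ynoic acid (propiolic acid)
Product: 16 3-[4-(ethoxymethoxy)-3,5-bis(3-methylbut-2-en-1-yl)phenyl]prop-2-ynoic acid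
Conditions: 15 (1.2 equiv), Pd(PPh3)4 (5 mol %), DBU (2.4 equiv), DMSO, 35 °C, 12 h; cold citric acid (aq) to pH 4; used promptly
Reagents that add atoms: none
Why: Copper-free Sonogashira coupling of the aryl iodide with the DBU salt of propiolic acid at a temperature below that at which arylpropiolates lose CO2; zerovalent palladium should insert into the C–I bond far faster than it touches the trisubstituted alkenes.

Step 8
Reactants: 16 3-[4-(ethoxymethoxy)-3,5-bis(3-methylbut-2-en-1-yl)phenyl]prop-2-ynoic acid; 10 3,5-bis(ethoxymethoxy)-2-(3-methylbut-2-en-1-yl)-6-(trimethylsilyl)phenyl trifluoromethanesulfonate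
Product: 19 5,7-bis(ethoxymethoxy)-2-[4-(ethoxymethoxy)-3,5-bis(3-methylbut-2-en-1-yl)phenyl]-8-(3-methylbut-2-en-1-yl)-4H-chromen-4-one, via aryne 17 (not isolated), via ortho-hydroxyaryl ynone 18 (not isolated)
Conditions: 10 (1.5 equiv), CsF (4 equiv), THF, 125 °C, sealed tube, 24 h
Reagents that add atoms: none
Why: Fluoride removes the silyl group of 10 and triflate leaves to give aryne 17; the caesium carboxylate of 16 adds through oxygen to C8a, the aryl anion formed at C4a attacks the ester carbonyl (4-exo-trig), and the strained adduct opens to the phenolate of ynone 18, so that the aryne has inserted into the C(=O)–O bond. The closest known reaction type is the fluoride-induced insertion of arynes into the C–O bond of carboxylic acids, which with arylpropiolic acids runs on to flavones. Ring C then closes by 6-endo-dig oxa-Michael addition of the C8a phenolate to the ynone carbon that carries ring B, and protonation at C3 gives the 4-pyranone; no stereocentre is formed. The step needs one orientation of addition to the unsymmetrical aryne, and the acetal oxygen on C5, directly beside C4a, should secure it: its inductive pull distorts the triple bond so that nucleophiles attack the remote carbon C8a and the charge appears at C4a next to the C–O bond, while the alkyl (prenyl) group on C8 polarises far less. It also needs the acyl shift to outrun protonation of the aryl anion and the ynone to close endo and not exo, for which the high temperature in THF and the caesium phenolate are relied on; the prenyl double bond on C8 is held too close to the triple bond for an intramolecular ene reaction.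

Step 9
Reactants: 19 5,7-bis(ethoxymethoxy)-2-[4-(ethoxymethoxy)-3,5-bis(3-methylbut-2-en-1-yl)phenyl]-8-(3-methylbut-2-en-1-yl)-4H-chromen-4-one
Product: 20 Epimedonin L (5,7-dihydroxy-2-[4-hydroxy-3,5-bis(3-methylbut-2-en-1-yl)phenyl]-8-(3-methylbut-2-en-1-yl)-4H-chromen-4-one)
Conditions: 3 M HCl (aq)/MeOH 1:5, 40 °C, 2 h; NaHCO3 (aq)
Reagents that add atoms: none
Why: Acid-catalysed transacetalisation of the three ethoxymethyl ethers to methanol under the mild conditions in common use for ortho-prenylated phenols, kept short and warm and not hot so that the freed hydroxyl groups should not add across the prenyl double bonds (the target has no stereocentre).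

**Compound list**
1 | benzene-1,3,5-triol (phloroglucinol) | Oc1cc(O)cc(O)c1 | starting material
2 | chloromethyl ethyl ether | CCOCCl | starting material
3 | 5-(ethoxymethoxy)benzene-1,3-diol | CCOCOc1cc(O)cc(O)c1 | intermediate
4 | 3,5-bis(ethoxymethoxy)phenol | CCOCOc1cc(O)cc(OCOCC)c1 | intermediate
5 | 2-bromo-3,5-bis(ethoxymethoxy)phenol | CCOCOc1cc(O)c(Br)c(OCOCC)c1 | intermediate
6 | 1-bromo-3-methylbut-2-ene (prenyl bromide) | CC(C)=CCBr | starting material
7 | 2-bromo-3,5-bis(ethoxymethoxy)-6-(3-methylbut-2-en-1-yl)phenol | CCOCOc1cc(OCOCC)c(Br)c(O)c1CC=C(C)C | intermediate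
8 | [2-bromo-3,5-bis(ethoxymethoxy)-6-(3-methylbut-2-en-1-yl)phenoxy]trimethylsilane | CCOCOc1cc(OCOCC)c(Br)c(O[Si](C)(C)C)c1CC=C(C)C | intermediate
9 | lithium 3,5-bis(ethoxymethoxy)-2-(3-methylbut-2-en-1-yl)-6-(trimethylsilyl)phenolate | [Li+].CCOCOc1cc(OCOCC)c([Si](C)(C)C)c([O-])c1CC=C(C)C | intermediate
10 | 3,5-bis(ethoxymethoxy)-2-(3-methylbut-2-en-1-yl)-6-(trimethylsilyl)phenyl trifluoromethanesulfonate | CCOCOc1cc(OCOCC)c([Si](C)(C)C)c(OS(=O)(=O)C(F)(F)F)c1CC=C(C)C | intermediate
11 | 4-iodophenol | Oc1ccc(I)cc1 | starting material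
12 | 4-iodo-2-(3-methylbut-2-en-1-yl)phenol | CC(C)=CCc1cc(I)ccc1O | intermediate
13 | 4-iodo-2,6-bis(3-methylbut-2-en-1-yl)phenol | CC(C)=CCc1cc(I)cc(CC=C(C)C)c1O | intermediate
14 | 2-(ethoxymethoxy)-5-iodo-1,3-bis(3-methylbut-2-en-1-yl)benzene | CCOCOc1c(CC=C(C)C)cc(I)cc1CC=C(C)C | intermediate
15 | prop-2-ynoic acid (propiolic acid) | C#CC(=O)O | starting material
16 | 3-[4-(ethoxymethoxy)-3,5-bis(3-methylbut-2-en-1-yl)phenyl]prop-2-ynoic acid | CCOCOc1c(CC=C(C)C)cc(C#CC(=O)O)cc1CC=C(C)C | intermediate
17 | 3,5-bis(ethoxymethoxy)-6-(3-methylbut-2-en-1-yl)benzyne (1,2-didehydrobenzene) | CCOCOC1=CC(OCOCC)=C(CC=C(C)C)C#C1 | intermediate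
18 | 1-[4,6-bis(ethoxymethoxy)-2-hydroxy-3-(3-methylbut-2-en-1-yl)phenyl]-3-[4-(ethoxymethoxy)-3,5-bis(3-methylbut-2-en-1-yl)phenyl]prop-2-yn-1-one (present in step 8 as its caesium phenolate) | CCOCOc1cc(OCOCC)c(C(=O)C#Cc2cc(CC=C(C)C)c(OCOCC)c(CC=C(C)C)c2)c(O)c1CC=C(C)C | intermediate
19 | 5,7-bis(ethoxymethoxy)-2-[4-(ethoxymethoxy)-3,5-bis(3-methylbut-2-en-1-yl)phenyl]-8-(3-methylbut-2-en-1-yl)-4H-chromen-4-one | CCOCOc1cc(OCOCC)c2c(=O)cc(-c3cc(CC=C(C)C)c(OCOCC)c(CC=C(C)C)c3)oc2c1CC=C(C)C | intermediate
20 | Epimedonin L, 5,7-dihydroxy-2-[4-hydroxy-3,5-bis(3-methylbut-2-en-1-yl)phenyl]-8-(3-methylbut-2-en-1-yl)-4H-chromen-4-one | CC(C)=CCc1cc(-c2cc(=O)c3c(O)cc(O)c(CC=C(C)C)c3o2)cc(CC=C(C)C)c1O | target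

Total step count: 9. Longest linear sequence: 6 steps (steps 1, 2, 3, 4, 8, 9); steps 5 to 7 form the second branch.

**Steps most likely to fail**

Step 8. The aryl anion may be protonated by free acid before the acyl shift (an aryl ester instead of the ketone), the propiolate may lose CO2 at 125 °C, or the ynone may close 5-exo. The fallback sets out from 10 and 16 and comes back to the route at 18. Aryne 17 would be generated from 10 with CsF in N,N-dimethylformamide, where no acid is present: the amide oxygen adds at C8a, the aryl anion closes onto the amide carbon, and hydrolysis on aqueous work-up should give 4,6-bis(ethoxymethoxy)-2-hydroxy-3-(3-methylbut-2-en-1-yl)benzaldehyde F1. Acid 16 would be protodecarboxylated (CuCl cat., Et3N, MeCN, 60 °C) to 2-(ethoxymethoxy)-5-ethynyl-1,3-bis(3-methylbut-2-en-1-yl)benzene F2. The lithium acetylide of F2 (n-BuLi, THF, −78 °C; 2.2 equiv) would add to F1 to give racemic 1-[4,6-bis(ethoxymethoxy)-2-hydroxy-3-(3-methylbut-2-en-1-yl)phenyl]-3-[4-(ethoxymethoxy)-3,5-bis(3-methylbut-2-en-1-yl)phenyl]prop-2-yn-1-ol F3. MnO2 in CH2Cl2 would oxidise F3 to ynone 18, here isolated as the free phenol, and Et2NH in EtOH at rt would close ring C by 6-endo oxa-Michael addition to 19.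

Step 3. The phenoxide may be alkylated on oxygen, at the carbon between the two acetals, at the tertiary end of the allyl group, or twice with loss of aromaticity. The fallback sets out from 5 and comes back at 7, and delivers the prenyl group by sigmatropic shift instead of alkylation. O-Alkylation of 5 with 3-chloro-3-methylbut-1-yne (DBU, CuCl2 cat., MeCN, 0 °C) would give 2-bromo-1,5-bis(ethoxymethoxy)-3-[(2-methylbut-3-yn-2-yl)oxy]benzene F4. Semihydrogenation (H2, Pd/CaCO3 poisoned with Pb(OAc)2, quinoline, EtOAc) would give 2-bromo-1,5-bis(ethoxymethoxy)-3-[(2-methylbut-3-en-2-yl)oxy]benzene F5. Heating F5 in toluene at 110 °C should bring about the aromatic Claisen rearrangement to the only free ortho carbon, with allylic transposition to the linear prenyl group, giving 7.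

Step 2. Bromine may enter between the two acetal groups, or twice. The fallback sets out from 4 and comes back at 5, and replaces electrophilic substitution by directed ortho-metalation. Carbamoylation of 4 (Et2NCOCl, K2CO3, MeCN, reflux) would give 3,5-bis(ethoxymethoxy)phenyl N,N-diethylcarbamate F6. Lithiation beside the carbamate, the strongest director on the ring (s-BuLi, TMEDA, THF, −78 °C), and quenching with BrCF2CF2Br would give 2-bromo-3,5-bis(ethoxymethoxy)phenyl N,N-diethylcarbamate F7. Hydrolysis (KOH, EtOH/H2O, reflux) would free phenol 5.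

**Further compounds**
F1 | step 8 | 4,6-bis(ethoxymethoxy)-2-hydroxy-3-(3-methylbut-2-en-1-yl)benzaldehyde | CCOCOc1cc(OCOCC)c(C=O)c(O)c1CC=C(C)C
F2 | step 8 | 2-(ethoxymethoxy)-5-ethynyl-1,3-bis(3-methylbut-2-en-1-yl)benzene | CCOCOc1c(CC=C(C)C)cc(C#C)cc1CC=C(C)C
F3 | step 8 | racemic 1-[4,6-bis(ethoxymethoxy)-2-hydroxy-3-(3-methylbut-2-en-1-yl)phenyl]-3-[4-(ethoxymethoxy)-3,5-bis(3-methylbut-2-en-1-yl)phenyl]prop-2-yn-1-ol | CCOCOc1cc(OCOCC)c(C(O)C#Cc2cc(CC=C(C)C)c(OCOCC)c(CC=C(C)C)c2)c(O)c1CC=C(C)C
F4 | step 3 | 2-bromo-1,5-bis(ethoxymethoxy)-3-[(2-methylbut-3-yn-2-yl)oxy]benzene | CCOCOc1cc(OCOCC)c(Br)c(OC(C)(C)C#C)c1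
F5 | step 3 | 2-bromo-1,5-bis(ethoxymethoxy)-3-[(2-methylbut-3-en-2-yl)oxy]benzene | CCOCOc1cc(OCOCC)c(Br)c(OC(C)(C)C=C)c1
F6 | step 2 | 3,5-bis(ethoxymethoxy)phenyl N,N-diethylcarbamate | CCOCOc1cc(OCOCC)cc(OC(=O)N(CC)CC)c1
F7 | step 2 | 2-bromo-3,5-bis(ethoxymethoxy)phenyl N,N-diethylcarbamate | CCOCOc1cc(OCOCC)c(Br)c(OC(=O)N(CC)CC)c1
A1 | direct plan | ethyl 3-(3,5-dibromo-4-hydroxyphenyl)-3-oxopropanoate | CCOC(=O)CC(=O)c1cc(Br)c(O)c(Br)c1
A2 | direct plan | 2-(3,5-dibromo-4-hydroxyphenyl)-5,7-dihydroxy-4H-chromen-4-one | O=c1cc(-c2cc(Br)c(O)c(Br)c2)oc2cc(O)cc(O)c12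
A3 | direct plan | 2-[3,5-dibromo-4-(methoxymethoxy)phenyl]-8-iodo-5,7-bis(methoxymethoxy)-4H-chromen-4-one | COCOc1cc(OCOC)c2c(=O)cc(-c3cc(Br)c(OCOC)c(Br)c3)oc2c1I
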